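If the fall of Xa is counted in powers of ten, the early runs can be laid on one scale. A decade here means a tenfold fall in Xa.

all flasks: Xc 0.00400 M
- larch: Xa 0.0500 M; Xb 0.100 M
- maple: Xa 0.0250 M; Xb 0.0750 M
- alder: Xa 0.0250 M; Xb 0.100 M
- oak: Xa 0.0500 M; Xb 0.100 M; Xp 0.0150 M; time 26 h

| larch run: time / h | larch run: [Xa] / M | maple run: time / h | maple run: [Xa] / M | alder run: time / h | alder run: [Xa] / M |
|---|---|---|---|---|---|
| 4.3 | 0.0398 | 4.3 | 0.0218 | 4.3 | 0.0227 |
| 8.7 | 0.0329 | 8.7 | 0.0203 | 8.7 | 0.0206 |
| 13 | 0.0285 | 13 | 0.0187 | 13 | 0.0185 |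
| 17 | 0.0269 | 17 | 0.0194 | 17 | 0.0175 |
| 22 | 0.0261 | 22 | 0.0176 | 22 | 0.0159 |
| 26 | 0.0252 | 26 | 0.0165 | 26 | 0.0156 |

(scatter of a reading: 5 × 10⁻⁴ M)

1. order of the initial rate in [Xa], near the charge of the larch run, the rate being that where two percent of its Xa are Xp (one fixed amount of Xp, the same in the runs compared)
2. order of the initial rate in [Xb], near the charge of the larch run, the rate being that where two percent of its Xa are Xp
3. Xa in the oak run at 26 h, as a share of the Xa charged

- Overall: Xa + Xb -> Xp, with Xc as catalyst.
- Constant volume, constant temperature.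
- Bound and free are read together.
- An order is taken over about fifteen percent of the charge, up and down.

Minutes of the meeting on oak. Present: the forecaster and I.

I proposed one measure, the decade rate D: the decades of Xa lost per hour up to the first reading. Larch gave 0.0230 h⁻¹ and alder 0.00975 h⁻¹. So larch fell faster than alder, although a loss of first order in Xa, at the same Xb and Xc, gives both the same D.

I then pointed to Xp. Taking the mean [Xp] in that window as half the Xp made by the first reading, larch held 5.10 mM and alder 1.15 mM. I charged the whole difference in D to Xp, which is my assumption. This gave a reading of 3.37 L mol⁻¹ h⁻¹ for the seed gain g, the decade rate added per unit of [Xp] over that window. It carries the scatter of the readings.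

I applied g to oak. Its seed of 0.0150 M Xp, times g and added to alder's D, gives oak a D of 0.0602 h⁻¹. By my reckoning, oak's Xa stands at 55.1% of its charge at 4.3 h. The Xp made in oak adds to its seed, and I committed to a lower share at 26 h.

The forecaster gave an order of 1.9 in Xa, 0 in Xb, and 65% of the Xa left in oak at 26 h. The forecaster took the stall in larch, with the smaller fall in alder and maple, as a pattern “which suggests Xp inhibition or reversibility”, and expected the seed to bring the stall sooner in oak. We differed on the sign of the seed. My share at 4.3 h already lies below the forecast's share at 26 h.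

The flask gives an order of 1.2 in Xa, 0.77 in Xb, and 9.99% of the Xa left in oak at 26 h.

    Xc + Xa ⇌ Xc.Xa (21.28 L mol⁻¹ h⁻¹, 19.08 h⁻¹)
    Xc.Xa + Xb → Xp + Xc (107.6 L mol⁻¹ h⁻¹)
    Xa + Xb + Xp → 2 Xp (217.1 L² mol⁻² h⁻¹)
    2 Xb → Q (3.096 L mol⁻¹ h⁻¹)

Oak lost 1.00 decades by 26 h, and my seed term g[Xp] gave it 0.217 decades by 4.3 h. The main reason is autocatalysis, the path in which Xp helps turn Xa and Xb into more Xp. The oak run without that path keeps 84.8% of its Xa at 26 h. With g at zero, my reckoning leaves oak 0.0419 decades by 4.3 h, and the oak run without the path loses 0.0716 decades by 26 h.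

The numbers in the tables are simulated with constants of no real substance; the scatter is artificial.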